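Two questions stand on this flask, a time and a height.

- time up to 15 d at which intermediate B stands highest
- the amount of intermediate B, in percent of the substrate charged, at that time

| flask | substrate | reagent | remark | time |
|---|---|---|---|---|
| dusk | 2 M | 0.60 M | run made earlier |  |
| noon | 2 M | 2.4 M | run made earlier |  |
| autumn | 3 M | 1.2 M | run made earlier |  |
| flask | 2.0 M | 1.20 M |  | 15 d |

- dusk (time / d: intermediate B / %, target / %): 1.04: 4.5, 25.5; 1.67: 5.5, 31.8; 3.00: 6.5, 39.1; 5.00: 6.5, 41.9; 8.00: 6.9, 43.8; 12.0: 6.3, 43.8
- noon (time / d: intermediate B / %, target / %): 1.04: 15.5, 22.4; 1.67: 18.3, 27.4; 3.00: 20.7, 33.5; 5.00: 20.1, 36.5; 8.00: 17.1, 37.9; 12.0: 12.5, 37.5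
- autumn (time / d: intermediate B / %, target / %): 1.04: 6.9, 21.3; 2.08: 8.8, 29.1; 4.00: 9.5, 33.7; 6.00: 9.2, 34.8; 12.0: 7.9, 35.2

(readings scatter by 0.3 percentage points)

The flask has the substrate charge of the dusk and noon runs, and its reagent, 1.20 M, is their geometric mean, 1.20 M. On logarithms it therefore stands at their midpoint, and each landmark of its curve is reckoned here as the mean of their logarithms. After a steep start, intermediate B is near 8.35 % and target near 23.9 % at 1.04 d. Target has bent by 5.00 d, near 39.1 %, and runs towards a level near 40.7 %. Intermediate B reads highest at 8.00 d in dusk and 3.00 d in noon: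

crest time = 4.90 d

At those readings, intermediate B over target is 0.158 in dusk and 0.618 in noon. Against the logarithm of reagent, the logarithm of this ratio, a selectivity factor as read, has slope 0.986, close to first power.

midpoint = 0.312

This is the crest ratio, intermediate B over target where intermediate B stands highest. The autumn run, with the flask's reagent and more substrate, reads 0.282.

crest height = crest ratio × target = 12.2 %

The forecast gives 4.5 d, earlier than this reckoning, and 12 %, adding that “the peak is flat”.

The flask gives 4.35 d and 12.3 %.

    substrate + reagent ⇌ intermediate A (K = 0.180 L mol⁻¹, k = 3.20 × 10⁻⁵ L mol⁻¹ s⁻¹)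
    substrate + reagent → intermediate B (k = 2.20 × 10⁻⁶ L mol⁻¹ s⁻¹)
    substrate → target (k = 5.90 × 10⁻⁶ s⁻¹)
    reagent + intermediate B → side product (k = 4.40 × 10⁻⁷ L mol⁻¹ s⁻¹)
    2 substrate → homo dimer (k = 4.40 × 10⁻⁶ L mol⁻¹ s⁻¹)

With target at 39.5 % at that time, the flask's crest ratio is 0.311. The neighbouring flask is charged with 0.80 M of substrate and the same reagent, and ends with 54.0 % of target. The carried crest ratio times that end value gives 16.8 %. The neighbouring flask's intermediate B stands highest at 17.7 %, more than that reckoning.

The readings come from a simulation on assumed constants.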